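**Remark on the structure (assumption).** The SMILES has no stereo descriptor, so the hindered C5–C5' axis is treated as not configured and no atropselective step is planned. The hydroxyquinones are drawn as 2-hydroxy-1,4-quinone tautomers. Locants: ring A (chain ending in the 2-methoxyphenyl group) is C1(=O), C2(OH), C3(CH3), C4(=O), C5 (bond to ring B), C6 (chain); ring B (phenylethyl chain) uses the same locants with primes.

## The problem

The target is a 5,5'-linked dimer of two 2-hydroxy-3-methyl-1,4-benzoquinones, each with a 2-arylethyl chain at C6; the halves differ only by one methoxy group on the far arene of the ring A chain. The C5–C5' bond joins two hexasubstituted rings and has four ortho neighbours (C4=O and C6–chain on each side), so it is a poor bond to make between two finished rings. Because the halves are electronically alike, any dimerisation of monomers cannot favour the cross-product. Each ring needs one fixed order of substituents (from C5: C4=O, C3–CH3, C2–OH, C1=O, C6–chain), and an isomer with methyl and hydroxyl exchanged would be very hard to remove. There is no stereocentre to set. The hydroxyquinones are acidic, redox-active acceptors and should appear last, and whatever frees their OH groups must spare the aryl methyl ether. The enabling feature is this: C6–C5–C5'–C6' with its two chains is the skeleton of a 1,4-disubstituted buta-1,3-diene (at higher oxidation level a 1,3-diyne), and the other four carbons of each ring, C1(=O)–C2(OH)–C3(CH3)–C4(=O), are those of a methyl-substituted squaric acid. Both rings show the same pattern, so one C4 reagent can be annulated twice onto one C4 chain.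

## Retrosynthesis

**16 to 15.** The two C2–OH groups are taken back to methyl ethers. No skeletal bond is cut. A methoxyquinone is what squarate chemistry delivers, and a vinylogous ester can be saponified without touching the anisole ether.

**15 to 13 (via 14).** In each ring the C4–C5 bond is cut and C4 is re-bonded to C1, so each quinone becomes a 4-hydroxycyclobutenone on C6 of a (Z,Z)-diene. Compared with cutting C5–C5', this removes both hexasubstituted rings at once and leaves the crowded inter-ring bond as the unhindered central single bond of a diene. Compared with other ring cuts (alkyne plus carbene complex), it fixes the substituent order by connectivity and not by a steric preference. The forward step needs two thermal 4π openings and two 6π closures onto C5 and C5', and must tolerate the crowding when the second ring forms beside the first.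

**13 to 12 and two molecules of 11.** The two C6–C1 bonds (alkene carbon to carbinol carbon) are cut. Dione 11 takes organolithiums at the carbonyl next to C–OMe, which places C–OMe beside the future C1=O and C–CH3 beside the future C4=O. The forward step consumes two molecules of 11 per molecule of 12 and needs two intermolecular additions before the second C–Li can attack the first cyclobutenone.

**11 to 9 (via 10).** The C3–CH3 bond is cut: dimethyl squarate 9 plus MeLi, then transposition.

**12 to 8 to 7.** The C–Li bonds are traced to the C–Te bonds of tellurophene 8, and these to diyne 7. Hydroboration of a 1,3-diyne places boron on the inner carbons (C5/C5'), which is the wrong site. A chalcogenide nucleophile adds to the outer ones, and closing a ring with one tellurium atom guarantees metal on C6 and C6' with one alkene geometry.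

**7 to 5 and 6.** The C5–C5' bond is cut as an sp–sp bond (Cadiot–Chodkiewicz coupling of bromoalkyne 5 with alkyne 6). This is the only step where the halves meet as different species, and they play different roles, so the cross-product is the intended one. The bond that is tetra-ortho-substituted in 16 is made between two unhindered alkyne termini.

**5 to 4 to 1 and 2 (via 3).** The CH2–CH2 bond of the anisole chain is cut: benzyl bromide 1 plus lithiated silylpropyne 3 (from 2) gives 4, whose silyl group is exchanged for bromine. Alkyne 6 is bought.

## Roads not taken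

Alternative 1: Cut C5–C5' between two aromatic rings, the most obvious plan. Suzuki–Miyaura coupling of the hexasubstituted bromide A1 with the boronate A2 would give the heptamethyl ether A3; oxidative demethylation with (NH4)2Ce(NO3)6 would give 15. The chosen plan is better because each partner needs its own sequence from a trimethoxytoluene (formylation, olefination, hydrogenation, halogenation or borylation), where the chosen route builds both rings in one operation from 11. The coupling is also of the hardest class: an electron-rich, di-ortho-substituted bromide with a di-ortho-substituted boronate prone to protodeboronation. The final oxidation must then act on two trimethoxyarene rings beside an anisole.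

Alternative 2: Cut C5–C5' as in the presumed biosynthesis, by oxidative coupling of the monomeric hydroxyquinones A4 and A5 (or addition of the reduced form of one to the quinone of the other). The two monomers differ only by a methoxy group six bonds from the reacting carbon, so there is no bias for cross-coupling and 16 could be at best the major part of a statistical mixture of near-identical dimers. Quinone–hydroquinone redox exchange also scrambles any assigned donor and acceptor roles, and C–O coupling competes. The chosen plan settles the cross-junction in a coupling whose partners have different functions.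

Alternative 3: Keep diyne 7 but build the rings by a two-fold Dötz benzannulation with the alkenyl carbene complex A6 of zerovalent chromium, giving the bis(methoxyphenol) A7 and then 15 by oxidation. Alkyne insertion is oriented by the relative size of the two alkyne substituents. In the first annulation the alkynyl group is the smaller one; in the second, the new hexasubstituted aryl group is the larger. One reagent would therefore be asked for opposite orientations, and one ring would probably carry methyl and oxygen exchanged. The squarate route fixes this by which carbon bears lithium and which carbonyl is attacked, and it needs no stoichiometric chromium.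

Key step: step 7

## Steps

Step 1
Reactants: 1 1-(bromomethyl)-2-methoxybenzene; 2 trimethyl(prop-1-yn-1-yl)silane
Product: 4 [4-(2-methoxyphenyl)but-1-yn-1-yl]trimethylsilane, via lithiated silylpropyne 3 (not isolated)
Conditions: 2, n-BuLi, THF, –78 → –20 °C; then 1, –78 → 25 °C
Reagents that add atoms: none
Why: Propargylic deprotonation of 2 gives the silyl-stabilised anion 3, which is alkylated by the benzylic bromide at the propargylic carbon (SN2 alkylation of a lithiated silylpropyne); the silyl group blocks the alkyne terminus and disfavours the allenic product.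

Step 2
Reactants: 4 [4-(2-methoxyphenyl)but-1-yn-1-yl]trimethylsilane
Product: 5 1-(4-bromobut-3-yn-1-yl)-2-methoxybenzene
Conditions: NBS, AgNO3 (10 mol %), acetone, 25 °C, dark
Reagents that add atoms: N-bromosuccinimide, O=C1CCC(=O)N1Br
Why: Silver-catalysed desilylative bromination: AgNO3 converts the C–Si bond into a silver acetylide that NBS brominates, giving the 1-bromoalkyne directly. In acetone without acid, NBS should not brominate the anisole ring at a competitive rate.

Step 3
Reactants: 5 1-(4-bromobut-3-yn-1-yl)-2-methoxybenzene; 6 but-3-yn-1-ylbenzene
Product: 7 1-methoxy-2-(8-phenylocta-3,5-diyn-1-yl)benzene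
Conditions: CuCl (5 mol %), NH2OH·HCl, n-BuNH2 (30% aq), 0 → 25 °C
Reagents that add atoms: none
Why: Cadiot–Chodkiewicz coupling: the copper acetylide of 6 (copper kept monovalent by NH2OH·HCl) reacts with bromoalkyne 5. The two alkynes enter in different roles, so the unsymmetrical diyne is the direct product.

Step 4
Reactants: 7 1-methoxy-2-(8-phenylocta-3,5-diyn-1-yl)benzene
Product: 8 2-[2-(2-methoxyphenyl)ethyl]-5-(2-phenylethyl)tellurophene
Conditions: Te, NaBH4, EtOH, 78 °C; then 7, THF, 25 → 60 °C
Reagents that add atoms: sodium telluride, [Na+].[Na+].[Te-2], made in the flask from tellurium, [Te]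
Why: Telluride adds to an outer carbon of the diyne (the inner carbon takes the charge and is protonated by ethanol), and the tellurolate then closes by 5-endo-dig addition onto the other outer carbon. This is the known tellurophene synthesis from 1,3-diynes, and it puts tellurium on exactly the two chain-bearing carbons.

Step 5
Reactants: 9 3,4-dimethoxycyclobut-3-ene-1,2-dione
Product: 11 3-methoxy-4-methylcyclobut-3-ene-1,2-dione, via lithium alkoxide 10 (not isolated)
Conditions: MeLi, THF, –78 °C; (CF3CO)2O, –78 °C; then H2O
Reagents that add atoms: methyllithium, [Li]C; water, O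
Why: 1,2-Addition of MeLi to one squarate carbonyl, then trifluoroacetylation and loss of the tertiary oxygen with allylic transposition; water adds at the methoxy-stabilised cation and methanol leaves, so the new carbonyl oxygen comes from water. This is the standard squarate-to-alkylcyclobutenedione sequence.

Step 6
Reactants: 8 2-[2-(2-methoxyphenyl)ethyl]-5-(2-phenylethyl)tellurophene; 11 3-methoxy-4-methylcyclobut-3-ene-1,2-dione (two molecules enter the product)
Product: 13 4,4'-[(3Z,5Z)-1-(2-methoxyphenyl)-8-phenylocta-3,5-diene-3,6-diyl]bis(4-hydroxy-3-methoxy-2-methylcyclobut-2-en-1-one) (mixture of diastereomers at the two carbinol carbons), via dilithiodiene 12 (not isolated)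
Conditions: n-BuLi (2.05 equiv), THF, –78 °C; cannula into 11 (3 equiv), THF, –78 °C; aq NH4Cl, –78 °C
Reagents that add atoms: 3-methoxy-4-methylcyclobut-3-ene-1,2-dione 11 (the second of the two molecules taken up), COC1=C(C)C(=O)C1=O
Why: Two tellurium–lithium exchanges open the ring with retention to dilithiodiene 12 (the known ring opening of tellurophenes by alkyllithiums), and each of the two alkenyllithium ends adds 1,2 to the ketone-like carbonyl of one molecule of 11 (the one next to C–OMe; the other is a vinylogous ester), so one molecule of 12 takes up two molecules of 11. Inverse addition into excess 11 at –78 °C is meant to outrun attack of the second C–Li on the deactivated carbonyl of the first adduct. The two carbinol centres form without control and are erased in step 7.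

Step 7
Reactants: 13 4,4'-[(3Z,5Z)-1-(2-methoxyphenyl)-8-phenylocta-3,5-diene-3,6-diyl]bis(4-hydroxy-3-methoxy-2-methylcyclobut-2-en-1-one)
Product: 15 2-methoxy-5-[4-methoxy-5-methyl-3,6-dioxo-2-(2-phenylethyl)cyclohexa-1,4-dien-1-yl]-6-[2-(2-methoxyphenyl)ethyl]-3-methylcyclohexa-2,5-diene-1,4-dione, via bis-hydroquinone 14 (not isolated)
Conditions: p-xylene, 140 °C, Ar; then Ag2O, Et2O, 25 °C
Reagents that add atoms: none
Why: Each 4-hydroxycyclobutenone opens by thermal conrotatory 4π ring opening in which the hydroxyl rotates outward and the alkenyl group inward, giving a dienylketene whose ketene carbon lies next to C5 (or C5'). A 6π electrocyclisation then joins the ketene carbon (future C4) to the diene CH (C5), and enolisation of the cyclohexadienone gives the hydroquinone; this is the Moore–Liebeskind benzannulation of 4-alkenyl-4-hydroxycyclobutenones, here run twice in one molecule. Both rings close in the same mode, a six-membered 6π electrocyclic closure followed by aromatisation, and the C5–C5' bond, already present as the diene single bond, becomes the inter-ring bond without being formed between two rings. No stereocentre is created: the carbinol centres of 13 are lost and the axis is not configured. Regiochemistry needs no selectivity because connectivity fixes it (a carbinol carbon next to C–OMe and bonded to the chain-bearing alkene carbon gives C2–OMe beside C1=O beside C6). The selectivity that is needed is 6π over 8π closure of the first ketene across the (Z,Z)-diene; the 8π mode would have to bond to the fully substituted alkene carbon bearing the second cyclobutenone and gives a product that cannot aromatise, whereas the 6π product aromatises irreversibly. The second closure occurs at a CH whose inner substituent is the newly formed ring; the ketene carbon is attacked in its own plane and such closures tolerate inward substituents, but this is the most demanding point of the step. Ag2O then oxidises the air-sensitive bis-hydroquinone 14 to the bis-quinone without touching the anisole ring.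

Step 8
Reactants: 15 2-methoxy-5-[4-methoxy-5-methyl-3,6-dioxo-2-(2-phenylethyl)cyclohexa-1,4-dien-1-yl]-6-[2-(2-methoxyphenyl)ethyl]-3-methylcyclohexa-2,5-diene-1,4-dione
Product: 16 2-hydroxy-5-[4-hydroxy-5-methyl-3,6-dioxo-2-(2-phenylethyl)cyclohexa-1,4-dien-1-yl]-6-[2-(2-methoxyphenyl)ethyl]-3-methylcyclohexa-2,5-diene-1,4-dione
Conditions: NaOH (2 M aq), MeOH, 25 °C; then HCl (1 M aq)
Reagents that add atoms: sodium hydroxide, [Na+].[OH-]
Why: Vinylogous ester saponification by addition–elimination of hydroxide at C2 and C2' (every other ring position is substituted) gives the stabilised hydroxyquinone anions, which are protonated to the 2-hydroxy-1,4-quinone tautomer. The aryl methyl ether is inert to aqueous base.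

## Compound list

1 | 1-(bromomethyl)-2-methoxybenzene | COc1ccccc1CBr | starting material
2 | trimethyl(prop-1-yn-1-yl)silane | CC#C[Si](C)(C)C | starting material
3 | 3-lithio-1-(trimethylsilyl)prop-1-yne (formed in the flask) | [Li]CC#C[Si](C)(C)C | intermediate
4 | [4-(2-methoxyphenyl)but-1-yn-1-yl]trimethylsilane | COc1ccccc1CCC#C[Si](C)(C)C | intermediate
5 | 1-(4-bromobut-3-yn-1-yl)-2-methoxybenzene | COc1ccccc1CCC#CBr | intermediate
6 | but-3-yn-1-ylbenzene | C#CCCc1ccccc1 | starting material
7 | 1-methoxy-2-(8-phenylocta-3,5-diyn-1-yl)benzene | COc1ccccc1CCC#CC#CCCc1ccccc1 | intermediate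
8 | 2-[2-(2-methoxyphenyl)ethyl]-5-(2-phenylethyl)tellurophene | COc1ccccc1CCC1=CC=C(CCc2ccccc2)[Te]1 | intermediate
9 | 3,4-dimethoxycyclobut-3-ene-1,2-dione (dimethyl squarate) | COC1=C(OC)C(=O)C1=O | starting material
10 | lithium 2,3-dimethoxy-1-methyl-4-oxocyclobut-2-en-1-olate (formed in the flask) | COC1=C(OC)C(C)([O-])C1=O.[Li+] | intermediate
11 | 3-methoxy-4-methylcyclobut-3-ene-1,2-dione | COC1=C(C)C(=O)C1=O | intermediate
12 | (3E,5E)-3,6-dilithio-1-(2-methoxyphenyl)-8-phenylocta-3,5-diene, each lithium cis to the other alkene carbon (formed in the flask) | [Li]/C(CCc1ccccc1OC)=C\C=C(/[Li])CCc1ccccc1 | intermediate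
13 | 4,4'-[(3Z,5Z)-1-(2-methoxyphenyl)-8-phenylocta-3,5-diene-3,6-diyl]bis(4-hydroxy-3-methoxy-2-methylcyclobut-2-en-1-one), mixture of diastereomers | COC1=C(C)C(=O)C1(O)/C(CCc1ccccc1OC)=C\C=C(/C1(O)C(OC)=C(C)C1=O)CCc1ccccc1 | intermediate
14 | 4,4'-dimethoxy-6-[2-(2-methoxyphenyl)ethyl]-3,3'-dimethyl-6'-(2-phenylethyl)[1,1'-biphenyl]-2,2',5,5'-tetrol (formed in the flask) | COc1c(O)c(CCc2ccccc2OC)c(-c2c(CCc3ccccc3)c(O)c(OC)c(C)c2O)c(O)c1C | intermediate
15 | 2-methoxy-5-[4-methoxy-5-methyl-3,6-dioxo-2-(2-phenylethyl)cyclohexa-1,4-dien-1-yl]-6-[2-(2-methoxyphenyl)ethyl]-3-methylcyclohexa-2,5-diene-1,4-dione | COC1=C(C)C(=O)C(C2=C(CCc3ccccc3)C(=O)C(OC)=C(C)C2=O)=C(CCc2ccccc2OC)C1=O | intermediate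
16 | 2-hydroxy-5-[4-hydroxy-5-methyl-3,6-dioxo-2-(2-phenylethyl)cyclohexa-1,4-dien-1-yl]-6-[2-(2-methoxyphenyl)ethyl]-3-methylcyclohexa-2,5-diene-1,4-dione (CNP0202346.0) | COc1ccccc1CCC1=C(C2=C(CCc3ccccc3)C(=O)C(O)=C(C)C2=O)C(=O)C(C)=C(O)C1=O | target

## Step count and risks

Total steps: 8. Longest linear sequence: 7 steps (1, 2, 3, 4, 6, 7, 8); step 5 is a one-step branch.

**Step 7 (key step).** The most likely failure is slow closure of the second ring. Once the first ring has aromatised, the second dienylketene must close onto a CH whose inward substituent is a hexasubstituted ring, so the ketene may be lost to dimerisation or to capture by a phenolic OH before it cyclises. An 8π closure of the first ketene across the (Z,Z)-diene is a second way for material to leave the path. The fallback sets out from 5, 6 and 11 and returns at 15; it closes the rings one at a time from monolithium reagents, each time onto a carbon whose inward group is small. syn-Bromoboration of 6 (BBr3, then pinacol) would give the (Z)-2-bromoalkenyl boronate F1. Suzuki–Miyaura coupling of F1 with bromoalkyne 5 (Pd(PPh3)4, K3PO4) would give the (Z)-bromoenyne F2. Bromine–lithium exchange (t-BuLi, –78 °C) and addition to 11 would give the mono(hydroxycyclobutenone) F3. Thermolysis would close ring B onto a carbon with only the linear alkynyl group inside and give the alkynyl hydroquinone F4, which is methylated (Me2SO4, K2CO3) to the aryl alkyne F5. syn-Hydrozirconation with Cp2Zr(H)Cl, zirconium going to the alkyne carbon away from the di-ortho-substituted ring, and iodinolysis would give the (E)-alkenyl iodide F6. Iodine–lithium exchange and addition to 11 would give the hydroxycyclobutenone F7, in which the closing CH has hydrogen on its inner side. Thermolysis would give the hydroquinone–trimethoxyarene F8, and (NH4)2Ce(NO3)6 would oxidise both rings of F8 to the quinone level, which is 15.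

**Step 6.** The most likely failure is ring closure of the mono-adduct. After the first addition the second C–Li is held by the (Z,Z)-diene within reach of the remaining vinylogous-ester carbonyl of the new cyclobutenone, and intramolecular 1,2-addition may compete with capture of a second molecule of 11. The fallback sets out from 9 and 12 and returns at 13; it uses an electrophile whose second carbonyl is masked until both C–C bonds exist. Monoketalisation of 9 (Me3SiOCH2CH2OSiMe3, Me3SiOTf cat.) would give the squarate monoketal F9. MeLi addition and (CF3CO)2O-induced transposition, as in step 5, would give the methyl ketal enone F10, whose only carbonyl is the one next to C–OMe. Dilithiodiene 12 would add to two molecules of F10 to give the bis-ketal diol F11, which has no carbonyl for the second C–Li to attack. Mild aqueous acid (oxalic acid, THF/H2O) would unmask the two ketones to give 13.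

**Step 4.** The dialkyl diyne is a weaker acceptor than the aryl diynes on which this heterocyclisation is usually run, so base-induced prototropic isomerisation of the CH2–C≡C units or over-reduction may compete with telluride addition. The fallback runs from 7 to 12. Two separate anti-hydrotellurations with butanetellurolate under reducing, weakly basic conditions ((BuTe)2, NaBH4, EtOH, reflux) would give the open-chain (3Z,5Z)-bis(butyl telluride) F12, with tellurium again on the outer carbons and cis to the diene. n-BuLi (one equivalent per tellurium, in slight excess) would then give 12 directly by two tellurium–lithium exchanges.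

**Step 8.** Base-induced degradation of the bis-quinone (deprotonation of the CH2 next to a quinone ring, then quinone methide chemistry) may set in before the second ether has been exchanged. The fallback runs from 15 to 16 and cleaves the ethers at the hydroquinone oxidation level. Na2S2O4 would reduce 15 to 14. BCl3 (CH2Cl2, –78 → 0 °C) would cleave the two methyl ethers next to a boron-bound phenol oxygen and spare the isolated anisole ether, giving the biphenylhexol F13. Ag2O would oxidise each 1,2,4-triol ring of F13 to the hydroxyquinone, 16.

## Further compounds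

F1 | step 7 | 2-[(1Z)-2-bromo-4-phenylbut-1-en-1-yl]-4,4,5,5-tetramethyl-1,3,2-dioxaborolane | Br/C(CCc1ccccc1)=C\B1OC(C)(C)C(C)(C)O1
F2 | step 7 | 1-[(5Z)-6-bromo-8-phenyloct-5-en-3-yn-1-yl]-2-methoxybenzene | Br/C(CCc1ccccc1)=C\C#CCCc1ccccc1OC
F3 | step 7 | 4-hydroxy-3-methoxy-4-[(3Z)-8-(2-methoxyphenyl)-1-phenyloct-3-en-5-yn-3-yl]-2-methylcyclobut-2-en-1-one | COC1=C(C)C(=O)C1(O)/C(CCc1ccccc1)=C\C#CCCc1ccccc1OC
F4 | step 7 | 2-methoxy-5-[4-(2-methoxyphenyl)but-1-yn-1-yl]-3-methyl-6-(2-phenylethyl)benzene-1,4-diol | COc1c(O)c(CCc2ccccc2)c(C#CCCc2ccccc2OC)c(O)c1C
F5 | step 7 | 1,2,4-trimethoxy-5-[4-(2-methoxyphenyl)but-1-yn-1-yl]-3-methyl-6-(2-phenylethyl)benzene | COc1c(OC)c(CCc2ccccc2)c(C#CCCc2ccccc2OC)c(OC)c1C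
F6 | step 7 | 1-[(1E)-2-iodo-4-(2-methoxyphenyl)but-1-en-1-yl]-2,4,5-trimethoxy-3-methyl-6-(2-phenylethyl)benzene | COc1c(OC)c(CCc2ccccc2)c(/C=C(/I)CCc2ccccc2OC)c(OC)c1C
F7 | step 7 | 4-hydroxy-3-methoxy-4-{(1E)-4-(2-methoxyphenyl)-1-[2,4,5-trimethoxy-3-methyl-6-(2-phenylethyl)phenyl]but-1-en-2-yl}-2-methylcyclobut-2-en-1-one | COC1=C(C)C(=O)C1(O)/C(CCc1ccccc1OC)=C/c1c(CCc2ccccc2)c(OC)c(OC)c(C)c1OC
F8 | step 7 | 2',4,4',5'-tetramethoxy-6-[2-(2-methoxyphenyl)ethyl]-3,3'-dimethyl-6'-(2-phenylethyl)[1,1'-biphenyl]-2,5-diol | COc1c(O)c(CCc2ccccc2OC)c(-c2c(CCc3ccccc3)c(OC)c(OC)c(C)c2OC)c(O)c1C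
F9 | step 6 | 2,3-dimethoxy-5,8-dioxaspiro[3.4]oct-2-en-1-one | COC1=C(OC)C2(OCCO2)C1=O
F10 | step 6 | 2-methoxy-3-methyl-5,8-dioxaspiro[3.4]oct-2-en-1-one | COC1=C(C)C2(OCCO2)C1=O
F11 | step 6 | 1,1'-[(3Z,5Z)-1-(2-methoxyphenyl)-8-phenylocta-3,5-diene-3,6-diyl]bis(2-methoxy-3-methyl-5,8-dioxaspiro[3.4]oct-2-en-1-ol), mixture of diastereomers | COC1=C(C)C2(OCCO2)C1(O)/C(CCc1ccccc1OC)=C\C=C(/C1(O)C(OC)=C(C)C12OCCO2)CCc1ccccc1
F12 | step 4 | 1-[(3Z,5Z)-3,6-bis(butyltellanyl)-8-phenylocta-3,5-dien-1-yl]-2-methoxybenzene | CCCC[Te]/C(CCc1ccccc1OC)=C\C=C(/[Te]CCCC)CCc1ccccc1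
F13 | step 8 | 6-[2-(2-methoxyphenyl)ethyl]-3,3'-dimethyl-6'-(2-phenylethyl)[1,1'-biphenyl]-2,2',4,4',5,5'-hexol | COc1ccccc1CCc1c(O)c(O)c(C)c(O)c1-c1c(CCc2ccccc2)c(O)c(O)c(C)c1O
A1 | alternative 1 | 1-bromo-2,4,5-trimethoxy-6-[2-(2-methoxyphenyl)ethyl]-3-methylbenzene | COc1c(OC)c(C)c(OC)c(Br)c1CCc1ccccc1OC
A2 | alternative 1 | 4,4,5,5-tetramethyl-2-[2,4,5-trimethoxy-3-methyl-6-(2-phenylethyl)phenyl]-1,3,2-dioxaborolane | COc1c(OC)c(C)c(OC)c(B2OC(C)(C)C(C)(C)O2)c1CCc1ccccc1
A3 | alternative 1 | 2,2',4,4',5,5'-hexamethoxy-6-[2-(2-methoxyphenyl)ethyl]-3,3'-dimethyl-6'-(2-phenylethyl)-1,1'-biphenyl | COc1c(OC)c(C)c(OC)c(-c2c(OC)c(C)c(OC)c(OC)c2CCc2ccccc2)c1CCc1ccccc1OC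
A4 | alternative 2 | 2-hydroxy-3-methyl-6-(2-phenylethyl)cyclohexa-2,5-diene-1,4-dione | CC1=C(O)C(=O)C(CCc2ccccc2)=CC1=O
A5 | alternative 2 | 2-hydroxy-6-[2-(2-methoxyphenyl)ethyl]-3-methylcyclohexa-2,5-diene-1,4-dione | CC1=C(O)C(=O)C(CCc2ccccc2OC)=CC1=O
A6 | alternative 3 | pentacarbonyl[(2E)-1,3-dimethoxy-2-methylprop-2-en-1-ylidene]chromium | CO/C=C(\C)C(OC)=[Cr](=C=O)(=C=O)(=C=O)(=C=O)=C=O
A7 | alternative 3 | 2,2',4,4'-tetramethoxy-6-[2-(2-methoxyphenyl)ethyl]-3,3'-dimethyl-6'-(2-phenylethyl)[1,1'-biphenyl]-5,5'-diol | COc1c(O)c(CCc2ccccc2OC)c(-c2c(CCc3ccccc3)c(O)c(OC)c(C)c2OC)c(OC)c1C
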